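Saturday's charges half the L of Friday's, and E is a fixed loading on L, so Saturday's also holds half the E.

    E → 2 D (k1 = 0.27 s⁻¹)
    L + D → G + Z (k2 = 5.2 × 10⁶ M⁻¹ s⁻¹)
    L + G → Z + G, rate k3*[G]*[L] (k3 = 3.2 × 10⁵ M⁻¹ s⁻¹)
    2 G → G2 (k4 = 1.6 × 10⁶ M⁻¹ s⁻¹)

- Saturday's: L 0.0050 M (fed, over 1.5 s); E 0.2 mol%; time 1.5 s
- Friday's: L 0.010 M (fed, over 1.5 s); E 0.2 mol%; time 1.5 s

- where a step has two of a species, its rate is k times that concentration squared, and two are used at each turn
- the average divides the monomer in chains by the number of chains, living and dead together; two radicals that join make one chain
- run time (Saturday's): 1.5 s

- which of the two ends with the longer chains by the average number of monomer units in a chain (living and dead chains, two that joined counted as one) ("neither" if they lie within 10%) (Saturday's / Friday's / neither)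
- average number of monomer units in a chain (living and dead chains, two that joined counted as one) at the end, Saturday's
- average number of monomer units in a chain (living and dead chains, two that joined counted as one) at the end, Friday's

Count turnovers, and take Saturday's in slow motion. In the first instants of Saturday's, E gives D at 5.40 × 10⁻⁶ M s⁻¹. The half-life of E is 2.57 s, longer than the 1.5 s feed, so I hold E at its charge. Once L in Saturday's stands near half its charge, D waits 7.69 × 10⁻⁵ s for L. That is far shorter than the half-life of E, so I count each D as a G at once.

G then climbs until closing, at twice the closing constant times G squared, matches its supply. In Saturday's that plateau is 1.30 × 10⁻⁶ M, reached in about 0.241 s, which is shorter than the feed.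

In the middle, a unit of L in Saturday's waits 2.41 s for a G, longer than the feed, so I let L pile up. Its mean fed amount is half the charge. Each closing turn makes one chain, while L enters chains at the growth constant times G times L. The ratio of the two rates is the growth constant times L over the closing constant times G. With mean L and plateau G, Saturday's gives 385. Call this the turnover count: units of L entering chains per chain made.

Friday's doubles both L and E, so its plateau G stands higher by the square root of 2 and its count is 544. The ratio of 1.41 is beyond the margin, so I commit to Friday's.

The forecast also says Friday's, with 296 for Saturday's and 410 for Friday's, both lower than my counts. Its grounds include this: “Simpson integration leaves 77% of the feed as L on Saturday”.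

The flask gives Friday's, with 296 in Saturday's and 409 in Friday's. At 1.50 s, Saturday's holds 22.9% of its L charge as Z, and its length stands at 0.769 of the turnover count. Now cut Saturday's E to 0.05 mol%, a quarter of the loading. With L held, plateau G goes as the square root of E, so the count becomes 770, twice the first. That neighbour flask reads 532, with 11.8% of its L as Z, which is 0.691 of its count.

The rate constants are made up; the rest is arithmetic.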